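**Retrosynthetic overview**
1. Target 22 ⇐ face-selective epoxidation of the (E)-4,5-alkene of the ten-membered dienolide 21.
2. 21 ⇐ Pd(0)-catalysed decarboxylative ring contraction of the 12-membered allyl β-keto lactone 20 (C2–C3 bond made, CO2 lost).
3. 20 ⇐ acylketene macrolactonisation of hydroxy acid 17; 17 ⇐ Ni/Cr coupling (C7–C8) of iodobutenolide 12 with aldehyde 7, then acylations and allylic oxidation of the E-methyl (C3).
4. 12 ⇐ 3-methylbut-2-enal + methyl propiolate (asymmetric alkynylation, iodo-aldol/lactonisation); 7 ⇐ Cu-box aldol of tert-butyl pyruvate with a thioacetate enolsilane.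
5. Ring order: butenolide → 12-membered lactone → 10-membered carbocycle → epoxide.

Locants used below are germacranolide numbering of the target: C1 ketone, C4–C5 epoxide, C6 lactone CH–O, C7=C11, C8 CH–OCOEt, C10 C(CH3)OAc, C12 lactone C=O, C13 CH2OAc.

**Route**

Step 1
Reactants: 1 S-ethyl ethanethioate
Product: 2 [1-(ethylsulfanyl)ethenyl]oxy-trimethylsilane
Conditions: LDA, THF, −78 °C; TMSCl; distil
Reagents that add atoms: chlorotrimethylsilane, C[Si](C)(C)Cl
Why: Kinetic deprotonation gives the lithium thioester enolate, which is silylated on oxygen (silyl ketene thioacetal formation); no stereocentre is involved.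

Step 2
Reactants: 2 [1-(ethylsulfanyl)ethenyl]oxy-trimethylsilane; 3 tert-butyl 2-oxopropanoate
Product: 5 tert-butyl (2R)-4-(ethylsulfanyl)-2-hydroxy-2-methyl-4-oxobutanoate, via silylated aldol adduct 4 (not isolated)
Conditions: [Cu((R,R)-t-Bu-box)](OTf)2 (10 mol%), THF, −78 °C; 1 M HCl
Reagents that add atoms: none
Why: Evans Cu(II)–bis(oxazoline) Mukaiyama aldol: the pyruvate chelates copper through both carbonyls, the ligand blocks one ketone face and the enolsilane adds to the other, which sets C10 (R).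

Step 3
Reactants: 5 tert-butyl (2R)-4-(ethylsulfanyl)-2-hydroxy-2-methyl-4-oxobutanoate
Product: 6 tert-butyl (2R)-2-acetoxy-4-(ethylsulfanyl)-2-methyl-4-oxobutanoate
Conditions: Ac2O, Sc(OTf)3 (1 mol%), MeCN, −20 °C
Reagents that add atoms: acetic anhydride, CC(=O)OC(C)=O
Why: Lewis-acid-catalysed acetylation of the hindered tertiary alcohol is base-free, so the β-acyloxy thioester does not eliminate and C10 is untouched.

Step 4
Reactants: 6 tert-butyl (2R)-2-acetoxy-4-(ethylsulfanyl)-2-methyl-4-oxobutanoate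
Product: 7 tert-butyl (2R)-2-acetoxy-2-methyl-4-oxobutanoate
Conditions: Et3SiH, 10% Pd/C, acetone, rt; use at once
Reagents that add atoms: none
Why: Fukuyama reduction: Pd inserts into the acyl C–S bond and the silane delivers hydride, giving the aldehyde while the acetate and tert-butyl ester stay intact.

Step 5
Reactants: 8 3-methylbut-2-enal; 9 methyl prop-2-ynoate
Product: 10 methyl (4R)-4-hydroxy-6-methylhept-5-en-2-ynoate
Conditions: Me2Zn (3 equiv), ProPhenol (10 mol%, enantiomer giving 4R), Ph3PO (20 mol%), toluene, 4 °C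
Reagents that add atoms: none
Why: Trost ProPhenol dinuclear-zinc asymmetric alkynylation: the chiral zinc catalyst delivers the zinc propiolate to one face of the enal, which sets C6.

Step 6
Reactants: 10 methyl (4R)-4-hydroxy-6-methylhept-5-en-2-ynoate
Product: 12 (5R)-3-(hydroxymethyl)-4-iodo-5-(2-methylprop-1-enyl)furan-2(5H)-one, via iodo dienoate diol 11 (not isolated)
Conditions: Et2AlI (2.3 equiv), CH2Cl2, −40 to 0 °C; monomeric CH2O (from paraformaldehyde); 1 M HCl, NaI (cat.), THF, rt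
Reagents that add atoms: diethylaluminium iodide, CC[Al](I)CC; formaldehyde, C=O
Why: Halo-aldol (iodo-Baylis–Hillman type): iodide adds to C7 of the ynoate, the aluminium allenolate is hydroxymethylated at C11, and on acidification the isomer with the C6 hydroxyl cis to the ester lactonises while the other equilibrates by reversible iodide addition; C6 is not touched.

Step 7
Reactants: 12 (5R)-3-(hydroxymethyl)-4-iodo-5-(2-methylprop-1-enyl)furan-2(5H)-one; 7 tert-butyl (2R)-2-acetoxy-2-methyl-4-oxobutanoate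
Product: 13 tert-butyl (2R,4S)-2-acetoxy-4-hydroxy-4-[(2R)-4-(hydroxymethyl)-2-(2-methylprop-1-enyl)-5-oxo-2,5-dihydrofuran-3-yl]-2-methylbutanoate
Conditions: CrCl2 (4 equiv), NiCl2 (10 mol%), Kishi oxazoline–sulfonamide ligand (enantiomer giving 8S), Et3N, THF, rt
Reagents that add atoms: none
Why: Nozaki–Hiyama–Kishi coupling: Ni(0) inserts into the alkenyl C–I bond and transmetalates to Cr(III), whose chiral sulfonamide ligand directs addition to one aldehyde face and sets C8 (S) under non-basic conditions that spare C6–H and the β-acetoxy aldehyde.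

Step 8
Reactants: 13 tert-butyl (2R,4S)-2-acetoxy-4-hydroxy-4-[(2R)-4-(hydroxymethyl)-2-(2-methylprop-1-enyl)-5-oxo-2,5-dihydrofuran-3-yl]-2-methylbutanoate
Product: 15 tert-butyl (2R,4S)-2-acetoxy-4-[(2R)-4-(acetoxymethyl)-2-(2-methylprop-1-enyl)-5-oxo-2,5-dihydrofuran-3-yl]-2-methyl-4-(propanoyloxy)butanoate, via primary monoacetate 14 (not isolated)
Conditions: AcCl (1.05 equiv), 2,4,6-collidine, CH2Cl2, −78 °C; then (EtCO)2O (3 equiv), DMAP (0.2 equiv), −78 to 0 °C
Reagents that add atoms: acetyl chloride, CC(Cl)=O; propanoic anhydride, CCC(=O)OC(=O)CC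
Why: Site-selective acylation: the primary allylic hydroxyl is acetylated first at low temperature, then the hindered secondary C8 hydroxyl is propanoylated with DMAP catalysis before acetyl migration from C10 can occur; no stereocentre changes.

Step 9
Reactants: 15 tert-butyl (2R,4S)-2-acetoxy-4-[(2R)-4-(acetoxymethyl)-2-(2-methylprop-1-enyl)-5-oxo-2,5-dihydrofuran-3-yl]-2-methyl-4-(propanoyloxy)butanoate
Product: 16 (2R,4S)-2-acetoxy-4-[(2R)-4-(acetoxymethyl)-2-(2-methylprop-1-enyl)-5-oxo-2,5-dihydrofuran-3-yl]-2-methyl-4-(propanoyloxy)butanoic acid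
Conditions: TFA/CH2Cl2 (1:4), 0 °C, 1 h
Reagents that add atoms: none
Why: Acidolysis of the tert-butyl ester (loss of isobutene) frees the C1 acid, and the acetates, propanoate and lactone are stable to brief cold acid.

Step 10
Reactants: 16 (2R,4S)-2-acetoxy-4-[(2R)-4-(acetoxymethyl)-2-(2-methylprop-1-enyl)-5-oxo-2,5-dihydrofuran-3-yl]-2-methyl-4-(propanoyloxy)butanoic acid
Product: 17 (2R,4S)-2-acetoxy-4-{(2R)-4-(acetoxymethyl)-2-[(1E)-3-hydroxy-2-methylprop-1-enyl]-5-oxo-2,5-dihydrofuran-3-yl}-2-methyl-4-(propanoyloxy)butanoic acid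
Conditions: SeO2 (0.5 equiv), t-BuOOH (3 equiv), CH2Cl2, rt
Reagents that add atoms: selenium dioxide (catalytic oxygen carrier), O=[Se]=O; tert-butyl hydroperoxide (terminal oxygen source), CC(C)(C)OO
Why: Sharpless SeO2/t-BuOOH allylic oxidation: the ene reaction and [2,3]-shift oxidise the E-methyl of the electron-rich trisubstituted alkene, which gives the (E)-allylic alcohol (C3) and leaves the electron-poor butenolide alkene alone.

Step 11
Reactants: 17 (2R,4S)-2-acetoxy-4-{(2R)-4-(acetoxymethyl)-2-[(1E)-3-hydroxy-2-methylprop-1-enyl]-5-oxo-2,5-dihydrofuran-3-yl}-2-methyl-4-(propanoyloxy)butanoic acid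
Product: 20 (4E,6R,8S,10R)-12-membered allyl β-keto lactone [ring O–C3H2–C4(CH3)=C5H–C6H–C7–C8H(OCOEt)–C9H2–C10(CH3)(OAc)–C1(=O)–C2H2–C(=O); 13-acetoxy butenolide fused at C6–C7], via acyl Meldrum's acid 18 (not isolated), via acylketene 19 (not isolated)
Conditions: Meldrum's acid (1.2 equiv), DCC (1.2 equiv), DMAP (1.5 equiv), CH2Cl2, 0 °C to rt; filter; toluene (2 mM), 100 °C
Reagents that add atoms: 2,2-dimethyl-1,3-dioxane-4,6-dione (Meldrum's acid), CC1(C)OC(=O)CC(=O)O1
Why: Acylation of Meldrum's acid and thermolysis give an acylketene that is trapped at high dilution by the primary allylic alcohol (acylketene macrolactonisation of the Boeckman type), which forms the 12-membered β-keto lactone without touching a stereocentre.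

Step 12
Reactants: 20 (4E,6R,8S,10R)-12-membered allyl β-keto lactone
Product: 21 (4E,6R,8S,10R)-10,13-diacetoxy-1-oxo-8-(propanoyloxy)germacra-4,7(11)-dien-12,6-olide
Conditions: Pd(PPh3)4 (5 mol%), THF (5 mM), 25 °C
Reagents that add atoms: none
Why: Proposed new method: Pd(0) ionises the unhindered primary allyl ester C3–O bond of the macrolactone to a π-allyl-Pd/β-keto carboxylate ion pair, CO2 is lost, and the ketone enolate (only C2 can enolise because C10 is quaternary) recombines at the unsubstituted allyl terminus C3, so the 12-membered lactone contracts to the 10-membered carbocycle with the E alkene kept (syn π-allyl) and no new stereocentre; the closest known reactions are the Tsuji decarboxylative allylation of acyclic allyl β-keto esters and Pd-catalysed allylic macrocyclisations, which have not been shown as a macrolactone-to-carbocycle ring contraction.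

Step 13
Reactants: 21 (4E,6R,8S,10R)-10,13-diacetoxy-1-oxo-8-(propanoyloxy)germacra-4,7(11)-dien-12,6-olide
Product: 22 (4R,5R,6S,8S,10R)-10,13-diacetoxy-4,5-epoxy-1-oxo-8-(propanoyloxy)germacr-7(11)-en-12,6-olide
Conditions: DMDO (1.1 equiv), acetone, −20 °C
Reagents that add atoms: dimethyldioxirane, CC1(C)OO1
Why: Electrophilic epoxidation picks the only electron-rich alkene, and attack on the exposed outer face of the (E)-4,5-alkene in the ten-membered ring (as in the 4,5-epoxidation of related germacranolides with the same C6 configuration) is expected to give the trans (4R,5R) epoxide.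

**Compound list**
1 | S-ethyl ethanethioate | CCSC(C)=O | starting material
2 | [1-(ethylsulfanyl)ethenyl]oxy-trimethylsilane | C=C(SCC)O[Si](C)(C)C | intermediate
3 | tert-butyl 2-oxopropanoate (pyruvic acid as its tert-butyl ester; the tert-butyl protecting group is removed in step 9) | CC(=O)C(=O)OC(C)(C)C | starting material
4 | tert-butyl (2R)-4-(ethylsulfanyl)-2-methyl-4-oxo-2-(trimethylsilyloxy)butanoate | CCSC(=O)C[C@@](C)(O[Si](C)(C)C)C(=O)OC(C)(C)C | intermediate (not isolated)
5 | tert-butyl (2R)-4-(ethylsulfanyl)-2-hydroxy-2-methyl-4-oxobutanoate | CCSC(=O)C[C@@](C)(O)C(=O)OC(C)(C)C | intermediate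
6 | tert-butyl (2R)-2-acetoxy-4-(ethylsulfanyl)-2-methyl-4-oxobutanoate | CCSC(=O)C[C@@](C)(OC(C)=O)C(=O)OC(C)(C)C | intermediate
7 | tert-butyl (2R)-2-acetoxy-2-methyl-4-oxobutanoate | O=CC[C@@](C)(OC(C)=O)C(=O)OC(C)(C)C | intermediate
8 | 3-methylbut-2-enal | CC(C)=CC=O | starting material
9 | methyl prop-2-ynoate | C#CC(=O)OC | starting material
10 | methyl (4R)-4-hydroxy-6-methylhept-5-en-2-ynoate | COC(=O)C#C[C@H](O)C=C(C)C | intermediate
11 | methyl (2E,4R)-4-hydroxy-2-(hydroxymethyl)-3-iodo-6-methylhepta-2,5-dienoate | COC(=O)/C(CO)=C(/I)[C@H](O)C=C(C)C | intermediate (not isolated)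
12 | (5R)-3-(hydroxymethyl)-4-iodo-5-(2-methylprop-1-enyl)furan-2(5H)-one | CC(C)=C[C@H]1OC(=O)C(CO)=C1I | intermediate
13 | tert-butyl (2R,4S)-2-acetoxy-4-hydroxy-4-[(2R)-4-(hydroxymethyl)-2-(2-methylprop-1-enyl)-5-oxo-2,5-dihydrofuran-3-yl]-2-methylbutanoate | CC(C)=C[C@H]1OC(=O)C(CO)=C1[C@@H](O)C[C@@](C)(OC(C)=O)C(=O)OC(C)(C)C | intermediate
14 | tert-butyl (2R,4S)-2-acetoxy-4-[(2R)-4-(acetoxymethyl)-2-(2-methylprop-1-enyl)-5-oxo-2,5-dihydrofuran-3-yl]-4-hydroxy-2-methylbutanoate | CC(C)=C[C@H]1OC(=O)C(COC(C)=O)=C1[C@@H](O)C[C@@](C)(OC(C)=O)C(=O)OC(C)(C)C | intermediate (not isolated)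
15 | tert-butyl (2R,4S)-2-acetoxy-4-[(2R)-4-(acetoxymethyl)-2-(2-methylprop-1-enyl)-5-oxo-2,5-dihydrofuran-3-yl]-2-methyl-4-(propanoyloxy)butanoate | CC(C)=C[C@H]1OC(=O)C(COC(C)=O)=C1[C@@H](OC(=O)CC)C[C@@](C)(OC(C)=O)C(=O)OC(C)(C)C | intermediate
16 | (2R,4S)-2-acetoxy-4-[(2R)-4-(acetoxymethyl)-2-(2-methylprop-1-enyl)-5-oxo-2,5-dihydrofuran-3-yl]-2-methyl-4-(propanoyloxy)butanoic acid | CC(C)=C[C@H]1OC(=O)C(COC(C)=O)=C1[C@@H](OC(=O)CC)C[C@@](C)(OC(C)=O)C(O)=O | intermediate
17 | (2R,4S)-2-acetoxy-4-{(2R)-4-(acetoxymethyl)-2-[(1E)-3-hydroxy-2-methylprop-1-enyl]-5-oxo-2,5-dihydrofuran-3-yl}-2-methyl-4-(propanoyloxy)butanoic acid | OC/C(C)=C/[C@H]1OC(=O)C(COC(C)=O)=C1[C@@H](OC(=O)CC)C[C@@](C)(OC(C)=O)C(O)=O | intermediate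
18 | acyl Meldrum's acid of 17 (enol form: 5-(1-hydroxyalkylidene)-2,2-dimethyl-1,3-dioxane-4,6-dione, the alkylidene carbon being C1) | OC/C(C)=C/[C@H]1OC(=O)C(COC(C)=O)=C1[C@@H](OC(=O)CC)C[C@@](C)(OC(C)=O)C(O)=C1C(=O)OC(C)(C)OC1=O | intermediate (not isolated)
19 | acylketene from 18: (4R,6S)-4-acetoxy-6-{(2R)-4-(acetoxymethyl)-2-[(1E)-3-hydroxy-2-methylprop-1-enyl]-5-oxo-2,5-dihydrofuran-3-yl}-4-methyl-3-oxo-6-(propanoyloxy)hex-1-en-1-one | OC/C(C)=C/[C@H]1OC(=O)C(COC(C)=O)=C1[C@@H](OC(=O)CC)C[C@@](C)(OC(C)=O)C(=O)C=C=O | intermediate (not isolated)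
20 | (4E,6R,8S,10R)-12-membered allyl β-keto lactone: ring O–C3H2–C4(CH3)=C5H–C6H–C7–C8H(OCOEt)–C9H2–C10(CH3)(OAc)–C1(=O)–C2H2–C(=O), with the C6–O–C12(=O)–C11(CH2OAc)=C7 butenolide fused at C6–C7 | CCC(=O)O[C@H]1C[C@@](C)(OC(C)=O)C(=O)CC(=O)OC/C(C)=C/[C@H]2OC(=O)C(COC(C)=O)=C12 | intermediate
21 | (4E,6R,8S,10R)-10,13-diacetoxy-1-oxo-8-(propanoyloxy)germacra-4,7(11)-dien-12,6-olide | CCC(=O)O[C@H]1C[C@@](C)(OC(C)=O)C(=O)CC/C(C)=C/[C@H]2OC(=O)C(COC(C)=O)=C12 | intermediate
22 | (4R,5R,6S,8S,10R)-10,13-diacetoxy-4,5-epoxy-1-oxo-8-(propanoyloxy)germacr-7(11)-en-12,6-olide (CNP0285168.1) | CCC(=O)O[C@H]1C[C@@](C)(OC(C)=O)C(=O)CC[C@@]2(C)O[C@@H]2[C@H]2OC(=O)C(COC(C)=O)=C12 | target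

**Step count and risks**

Total steps: 13. Longest linear sequence: 11 (steps 1–4, then 7–13). The butenolide branch (steps 5–6) joins at step 7.

The three steps most likely to fail:

Step 12, the new ring contraction. Pd(0) could instead ionise the allylic lactone C6–O or the C13 acetate, and the unstabilised Pd enolate could take the acidic C6–H or attack the C10 acetate. The fallback uses known chemistry, sets out from 17 and comes back at 21. Methyl chloroformate and pyridine convert the allylic alcohol of 17 into the allylic methyl carbonate acid F1. Acylation of Meldrum's acid (DCC, DMAP) gives the acyl Meldrum's acid F2, which is heated with tert-butanol in toluene to give the open-chain tert-butyl β-keto ester carbonate F3. The established Pd(0) macrocyclisation of a stabilised β-keto ester anion onto an allylic carbonate (Pd(PPh3)4, dppe, THF, slow addition; the released methoxide is the base) then closes the ten-membered ring as the 2-(tert-butoxycarbonyl) ketone F4. TFA followed by gentle warming removes the ester carbon as isobutene and CO2 and gives 21. Here the nucleophile is a stabilised enolate, so proton and acyl transfer are not an issue.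

Step 6, the iodo-aldol/lactonisation. Formaldehyde capture by an internal, γ-oxygenated ynoate and the olefin geometry are not secured by close precedent. The fallback sets out from 8 and comes back at 12; it brings C13 in with the alkyne and C12 in by carbonylation. ProPhenol/Me2Zn alkynylation of 8 with tert-butyldimethyl(prop-2-ynyloxy)silane gives the propargylic alcohol F5. Iodine in CH2Cl2 adds anti to the alkyne and gives the (E)-diiodide F6. PdCl2(PPh3)2, CO (1 atm) and K2CO3 in dry THF carbonylate the C–I bond that lies cis to the carbinol, and the hydroxyl traps the acyl-palladium to give the silyl-protected iodobutenolide F7. HF·pyridine removes the silyl group and gives 12.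

Step 13, the final epoxidation. The face selectivity rests on the ring conformation and could favour the 4,5-epimer. The fallback sets out from 21 and comes back at 22; it delivers the oxygen to the opposite face. NBS in wet DME forms the bromonium ion on the face an electrophilic oxidant prefers, water opens it anti at the tertiary C4, and this gives the bromohydrin F8. Ag2O in DME then closes the epoxide with inversion at C5 to give 22.

**Further compounds**
F1 | step 12 | (2R,4S)-2-acetoxy-4-{(2R)-4-(acetoxymethyl)-2-[(1E)-3-(methoxycarbonyloxy)-2-methylprop-1-enyl]-5-oxo-2,5-dihydrofuran-3-yl}-2-methyl-4-(propanoyloxy)butanoic acid | COC(=O)OC/C(C)=C/[C@H]1OC(=O)C(COC(C)=O)=C1[C@@H](OC(=O)CC)C[C@@](C)(OC(C)=O)C(O)=O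
F2 | step 12 | acyl Meldrum's acid of F1 (enol form, not isolated) | COC(=O)OC/C(C)=C/[C@H]1OC(=O)C(COC(C)=O)=C1[C@@H](OC(=O)CC)C[C@@](C)(OC(C)=O)C(O)=C1C(=O)OC(C)(C)OC1=O
F3 | step 12 | tert-butyl (4R,6S)-4-acetoxy-6-{(2R)-4-(acetoxymethyl)-2-[(1E)-3-(methoxycarbonyloxy)-2-methylprop-1-enyl]-5-oxo-2,5-dihydrofuran-3-yl}-4-methyl-3-oxo-6-(propanoyloxy)hexanoate | COC(=O)OC/C(C)=C/[C@H]1OC(=O)C(COC(C)=O)=C1[C@@H](OC(=O)CC)C[C@@](C)(OC(C)=O)C(=O)CC(=O)OC(C)(C)C
F4 | step 12 | (4E,6R,8S,10R)-10,13-diacetoxy-2-(tert-butoxycarbonyl)-1-oxo-8-(propanoyloxy)germacra-4,7(11)-dien-12,6-olide (C2 epimers) | CCC(=O)O[C@H]1C[C@@](C)(OC(C)=O)C(=O)C(C(=O)OC(C)(C)C)C/C(C)=C/[C@H]2OC(=O)C(COC(C)=O)=C12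
F5 | step 6 | (4R)-1-(tert-butyldimethylsilyloxy)-6-methylhept-5-en-2-yn-4-ol | CC(C)=C[C@@H](O)C#CCO[Si](C)(C)C(C)(C)C
F6 | step 6 | (2E,4R)-1-(tert-butyldimethylsilyloxy)-2,3-diiodo-6-methylhepta-2,5-dien-4-ol | CC(C)=C[C@@H](O)/C(I)=C(\I)CO[Si](C)(C)C(C)(C)C
F7 | step 6 | (5R)-3-[(tert-butyldimethylsilyloxy)methyl]-4-iodo-5-(2-methylprop-1-enyl)furan-2(5H)-one | CC(C)=C[C@H]1OC(=O)C(CO[Si](C)(C)C(C)(C)C)=C1I
F8 | step 13 | (4R,5S,6S,8S,10R)-10,13-diacetoxy-5-bromo-4-hydroxy-1-oxo-8-(propanoyloxy)germacr-7(11)-en-12,6-olide | CCC(=O)O[C@H]1C[C@@](C)(OC(C)=O)C(=O)CC[C@@](C)(O)[C@@H](Br)[C@H]2OC(=O)C(COC(C)=O)=C12
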